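A direct plan would keep a phloroglucinol-derived benzene ring from the start and hang the three carbon arms on it one after another.
It would make 3,5-dimethoxy-2-(4-methoxybenzyl)phenol A1 (aryl Grignard addition to the salicylaldehyde, then ionic hydrogenation), convert it into the ortho-silylaryl triflate A2, and let the aryne from A2 insert into the central C–C bond of 1,3-bis(4-methoxyphenyl)propane-1,3-dione A3 to give the 1,5-diketone A4; double ionic hydrogenation and BBr3 would finish.
Weak point 1, the passage from A1 to A2 (carbamoylation, ortho-lithiation/silylation, carbamate-to-triflate exchange): three steps would add no skeletal atom, and the lithiation would have to beat lateral deprotonation of the diarylmethane CH2 beside the carbamate and the anionic Fries shift.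
Weak point 2, the aryne acyl-alkylation: the site of attack on an unsymmetrical, fully substituted aryne would rest on a methoxy inductive effect working against the flanking benzyl group, with a little-tested diaryl 1,3-diketone, on the most precious intermediate.
Weak point 3, the deoxygenation of both ketones of A4: the diaryl ketone sits between two ortho substituents, and acid could divert the 1,5-diketone into isochromenylium-type cycles that need not all drain to the hydrocarbon.

Plan of the new route
- Bonds cut (resorcinol numbering: C1/C3 oxygenated, C4/C6 benzylated, C5 carrying the arylethyl chain): first ring bonds C1–C6 and C2–C3, so that C1–C2 comes from ethoxyacetylene and C3–C4–C5–C6 from a cyclobutenone; then the C5–CH2 bond; then C3–C4 and C5–C6, which arise from two molecules of one ynol ether.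
- Ring order: the three anisole rings are bought, the cyclobutenone is made first (step 2), and the central benzene ring is made last from it (step 4).
- Enabling feature: C1–C2(H)–C3 is a meta-dioxygenated unit with an unsubstituted CH between the oxygens, which is what a ketene carbonyl plus a terminal alkoxyacetylene deliver. The mirror plane through C2 and C5 makes C4 and C6 (each bearing CH2Ar) the C2 and C4 of a cyclobutenone whose two benzyl arms come from the same precursor.
- The weak steps do not arise: there is no aryne precursor, directing group or ketone deoxygenation. Every arm arrives at its final oxidation level, and the substitution pattern is fixed by the polarity of two ketene/ynol ether cycloadditions.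

Key step: step 4

Remark on the chemistry: the target is achiral; the stereocentres of 6, 9, 10, 12 and 14 are transient and are formed racemic; ethoxyacetylene is used as its commercial solution in hexanes.

Step 1
Reactants: 1 ethoxyacetylene (ethoxyethyne); 2 4-methoxybenzyl bromide
Product: 4 1-(3-ethoxyprop-2-yn-1-yl)-4-methoxybenzene, via lithium ethoxyacetylide 3 (not isolated)
Conditions: 1 (1.2 equiv), n-BuLi (1.1 equiv), THF, −78 °C; then 2, DMPU, −78 → 0 °C; aq. NaHCO3; filtration through Et3N-deactivated silica
Reagents that add atoms: n-butyllithium, [Li]CCCC (lithium present in 3 only)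
Why: Alkylation of a metallated 1-alkoxyalkyne (SN2 displacement of the activated benzylic bromide by the acetylide carbon, helped by the dipolar cosolvent) is the standard entry to 1-alkoxy-1-alkynes and forms no stereocentre.

Step 2
Reactants: 4 1-(3-ethoxyprop-2-yn-1-yl)-4-methoxybenzene (two molecules)
Product: 6 3-ethoxy-2,4-bis(4-methoxybenzyl)cyclobut-2-en-1-one (racemic), via (4-methoxybenzyl)ketene 5 (not isolated)
Conditions: toluene, 110 °C, argon, ethene vented
Reagents that add atoms: none
Why: Thermolysis of a 1-ethoxy-1-alkyne: a retro-ene reaction expels ethene to give aldoketene 5, which is trapped by [2+2] cycloaddition with unchanged 4 (the ynol ether carbon remote from oxygen bonds to the ketene carbonyl carbon), so the 2,4-dibenzyl-3-ethoxy pattern follows from polarity alone; the C4 stereocentre forms racemic and is erased in step 4.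

Step 3
Reactants: 6 3-ethoxy-2,4-bis(4-methoxybenzyl)cyclobut-2-en-1-one; 7 1-(2-bromoethyl)-4-methoxybenzene
Product: 10 2,4-bis(4-methoxybenzyl)-3-[2-(4-methoxyphenyl)ethyl]cyclobut-2-en-1-one (racemic), via 2-(4-methoxyphenyl)ethylmagnesium bromide 8 (not isolated), via tertiary cyclobutenol 9 (not isolated)
Conditions: 7, Mg, THF, rt; then 6, THF, −78 → 0 °C; then 1 M HCl, THF, rt
Reagents that add atoms: magnesium, [Mg] (present in 8 only); water, O (carbonyl oxygen of 10)
Why: 1,2-Addition of the Grignard reagent to the vinylogous ester carbonyl, then acid hydrolysis of the enol ether with loss of water (Stork–Danheiser-type carbonyl transposition), gives the 3-alkylcyclobutenone; because C2 and C4 of 6 carry the same group, a competing addition–elimination at C3 would give the same compound 10, whose C4 stereocentre is racemic and transient.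

Step 4
Reactants: 10 2,4-bis(4-methoxybenzyl)-3-[2-(4-methoxyphenyl)ethyl]cyclobut-2-en-1-one; 1 ethoxyacetylene
Product: 15 5-ethoxy-2,4-bis(4-methoxybenzyl)-3-[2-(4-methoxyphenyl)ethyl]phenol, via vinylketene 11 (not isolated), via 4-alkenylcyclobutenone 12 (not isolated), via dienylketene 13 (not isolated), via cyclohexadienone 14 (not isolated)
Conditions: 1 (3 equiv), toluene, sealed tube, 80 °C, then 110 °C
Reagents that add atoms: none
Why: Danheiser benzannulation: conrotatory 4π-electrocyclic opening of 10, with the C4 benzyl group rotating outward, gives (E)-vinylketene 11, which undergoes [2+2] cycloaddition with ethoxyacetylene (its nucleophilic CH carbon bonding to the ketene carbonyl carbon) to 4-alkenylcyclobutenone 12; a second 4π opening gives dienylketene 13, and 6π-electrocyclisation followed by tautomerisation of 14 gives phenol 15. The closest known reaction type is the thermal benzannulation of cyclobutenones with alkoxy- and siloxyacetylenes to resorcinol monoethers, including 2-substituted cyclobutenones that react through disubstituted ketenes. Two rings close: the transient four-membered ring of 12 by ketene–alkyne [2+2] cycloaddition, and the six-membered central ring by disrotatory 6π closure between the ketene carbon and the benzyl-bearing alkene terminus of 13. The stereocentres involved (C4 of 10, the quaternary carbon of 12, C6 of 14) are racemic and vanish on aromatisation, so none needs control; the only geometric demand is outward rotation of the C4 benzyl group, the normal torquoselectivity of an alkyl group, which keeps it clear of a 1,5-hydrogen shift and of the closing termini. The selectivity needed is regiochemical (oxygens meta with hydrogen between them, three carbon arms contiguous); it is secured by the fixed polarity of the ketene/ynol ether pair and by the fact that C2 and C4 of 10 carry the same 4-methoxybenzyl group. The rotamer of 13 that cannot cyclise recloses to 12 and is recycled at the reaction temperature.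

Step 5
Reactants: 15 5-ethoxy-2,4-bis(4-methoxybenzyl)-3-[2-(4-methoxyphenyl)ethyl]phenol
Product: 16 4,6-bis(4-hydroxybenzyl)-5-[2-(4-hydroxyphenyl)ethyl]benzene-1,3-diol
Conditions: BBr3 (8 equiv), CH2Cl2, −78 °C → rt; ice water
Reagents that add atoms: none
Why: Lewis-acid-mediated dealkylation of aryl alkyl ethers (boron coordinates each ether oxygen and bromide removes methyl or ethyl by SN2) should free the four masked phenols of a substrate that carries no other reactive function, giving the achiral target.

Compound list
1 | ethoxyacetylene (ethoxyethyne) | CCOC#C | starting material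
2 | 4-methoxybenzyl bromide | COc1ccc(CBr)cc1 | starting material
3 | lithium ethoxyacetylide | CCOC#C[Li] | intermediate (not isolated)
4 | 1-(3-ethoxyprop-2-yn-1-yl)-4-methoxybenzene | CCOC#CCc1ccc(OC)cc1 | intermediate
5 | 3-(4-methoxyphenyl)prop-1-en-1-one, (4-methoxybenzyl)ketene | COc1ccc(CC=C=O)cc1 | intermediate (not isolated)
6 | 3-ethoxy-2,4-bis(4-methoxybenzyl)cyclobut-2-en-1-one (racemic) | CCOC1=C(Cc2ccc(OC)cc2)C(=O)C1Cc1ccc(OC)cc1 | intermediate
7 | 1-(2-bromoethyl)-4-methoxybenzene | COc1ccc(CCBr)cc1 | starting material
8 | 2-(4-methoxyphenyl)ethylmagnesium bromide | COc1ccc(CC[Mg]Br)cc1 | intermediate (not isolated)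
9 | 3-ethoxy-2,4-bis(4-methoxybenzyl)-1-[2-(4-methoxyphenyl)ethyl]cyclobut-2-en-1-ol (racemic mixture of diastereomers, formed first as its magnesium alkoxide) | CCOC1=C(Cc2ccc(OC)cc2)C(O)(CCc2ccc(OC)cc2)C1Cc1ccc(OC)cc1 | intermediate (not isolated)
10 | 2,4-bis(4-methoxybenzyl)-3-[2-(4-methoxyphenyl)ethyl]cyclobut-2-en-1-one (racemic) | O=C1C(Cc2ccc(OC)cc2)=C(CCc2ccc(OC)cc2)C1Cc1ccc(OC)cc1 | intermediate (key-step precursor)
11 | (E)-2-(4-methoxybenzyl)-5-(4-methoxyphenyl)-3-[2-(4-methoxyphenyl)ethyl]penta-1,3-dien-1-one (vinylketene) | O=C=C(Cc1ccc(OC)cc1)/C(CCc1ccc(OC)cc1)=C/Cc1ccc(OC)cc1 | intermediate (not isolated)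
12 | 3-ethoxy-4-(4-methoxybenzyl)-4-[(E)-1,5-bis(4-methoxyphenyl)pent-2-en-3-yl]cyclobut-2-en-1-one (racemic) | O=C1C=C(OCC)C1(Cc1ccc(OC)cc1)/C(CCc1ccc(OC)cc1)=C/Cc1ccc(OC)cc1 | intermediate (not isolated)
13 | (3E,5E)-3-ethoxy-4-(4-methoxybenzyl)-7-(4-methoxyphenyl)-5-[2-(4-methoxyphenyl)ethyl]hepta-1,3,5-trien-1-one (dienylketene, ketenyl and alkenyl groups cis on the central double bond) | O=C=C/C(OCC)=C(Cc1ccc(OC)cc1)\C(CCc1ccc(OC)cc1)=C\Cc1ccc(OC)cc1 | intermediate (not isolated)
14 | 3-ethoxy-4,6-bis(4-methoxybenzyl)-5-[2-(4-methoxyphenyl)ethyl]cyclohexa-2,4-dien-1-one (racemic) | O=C1C=C(OCC)C(Cc2ccc(OC)cc2)=C(CCc2ccc(OC)cc2)C1Cc1ccc(OC)cc1 | intermediate (not isolated)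
15 | 5-ethoxy-2,4-bis(4-methoxybenzyl)-3-[2-(4-methoxyphenyl)ethyl]phenol | CCOc1cc(O)c(Cc2ccc(OC)cc2)c(CCc2ccc(OC)cc2)c1Cc1ccc(OC)cc1 | intermediate (key-step product)
16 | 4,6-bis(4-hydroxybenzyl)-5-[2-(4-hydroxyphenyl)ethyl]benzene-1,3-diol (achiral) | Oc1ccc(CCc2c(Cc3ccc(O)cc3)c(O)cc(O)c2Cc2ccc(O)cc2)cc1 | target

Total step count: 5. Longest linear sequence: 5 steps (1 and 2 → 4 → 6 → 10 → 15 → 16).

Steps most likely to fail

Step 4. The hindered, fully substituted ketene terminus of 11 may add to 1 more slowly than 1 is lost by its own retro-ene fragmentation at the temperature needed to open 10. Ketene 11 may also acylate the phenol as it forms; that would be reversed by KOH/MeOH on work-up. The fallback sets out from 10 and comes back at 15. Heating 10 in aqueous dioxane without alkyne would trap 11 as (E)-2-(4-methoxybenzyl)-5-(4-methoxyphenyl)-3-[2-(4-methoxyphenyl)ethyl]pent-3-enoic acid F1. Oxalyl chloride with catalytic DMF would give (E)-2-(4-methoxybenzyl)-5-(4-methoxyphenyl)-3-[2-(4-methoxyphenyl)ethyl]pent-3-enoyl chloride F2. Et3N at room temperature with excess 1 would regenerate 11 by dehydrochlorination under conditions where 1 is stable, and [2+2] cycloaddition would give 12. After removal of excess 1, brief heating in toluene would carry 12 through 13 and 14 to 15. Generating vinylketenes from unsaturated acid chlorides in the presence of ynol ethers is established resorcinol chemistry.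

Step 2. Product 6 is itself a cyclobutenone and may be drawn, on prolonged heating, into ring opening and further cycloaddition with 4; the ketene may also oligomerise. The fallback sets out from 4 and comes back at 6. Ketene 5 would be generated at room temperature from 3-(4-methoxyphenyl)propanoyl chloride F3 (from the commercial acid and oxalyl chloride) and Et3N in ether in the presence of 4. The [2+2] cycloaddition would then run without heating and consume only one molecule of 4.

Step 1. Base-induced propargyl-to-allenyl isomerisation at the doubly activated CH2 of 4 may occur, or displacement by the weakly nucleophilic lithium acetylide may be sluggish. The fallback sets out from 3 and comes back at 4. Transmetalation with ZnCl2 would give ethoxyethynylzinc chloride F4, and Pd(PPh3)4-catalysed Negishi coupling with 2 in THF at room temperature would replace the SN2 step by cross-coupling of a non-basic zinc acetylide.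

Further compounds
F1 | step 4 | (E)-2-(4-methoxybenzyl)-5-(4-methoxyphenyl)-3-[2-(4-methoxyphenyl)ethyl]pent-3-enoic acid (racemic) | OC(=O)C(Cc1ccc(OC)cc1)/C(CCc1ccc(OC)cc1)=C/Cc1ccc(OC)cc1
F2 | step 4 | (E)-2-(4-methoxybenzyl)-5-(4-methoxyphenyl)-3-[2-(4-methoxyphenyl)ethyl]pent-3-enoyl chloride (racemic) | ClC(=O)C(Cc1ccc(OC)cc1)/C(CCc1ccc(OC)cc1)=C/Cc1ccc(OC)cc1
F3 | step 2 | 3-(4-methoxyphenyl)propanoyl chloride | COc1ccc(CCC(=O)Cl)cc1
F4 | step 1 | ethoxyethynylzinc chloride | CCOC#C[Zn]Cl
A1 | direct plan | 3,5-dimethoxy-2-(4-methoxybenzyl)phenol | COc1ccc(Cc2c(O)cc(OC)cc2OC)cc1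
A2 | direct plan | 3,5-dimethoxy-2-(4-methoxybenzyl)-6-(trimethylsilyl)phenyl trifluoromethanesulfonate | COc1cc(OC)c([Si](C)(C)C)c(OS(=O)(=O)C(F)(F)F)c1Cc1ccc(OC)cc1
A3 | direct plan | 1,3-bis(4-methoxyphenyl)propane-1,3-dione | COc1ccc(C(=O)CC(=O)c2ccc(OC)cc2)cc1
A4 | direct plan | 2-[2-(4-methoxybenzoyl)-3,5-dimethoxy-6-(4-methoxybenzyl)phenyl]-1-(4-methoxyphenyl)ethanone | COc1ccc(C(=O)Cc2c(Cc3ccc(OC)cc3)c(OC)cc(OC)c2C(=O)c2ccc(OC)cc2)cc1
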